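**Retrosynthetic overview**
1. Target 25 ⇒ C1 alcohol 22 + angelic acid 23 (ester last). C11 comes from Ru–BINAP hydrogenation of the C11=C13 acrylic acid 19, C12 from carbonylation of the enol triflate of the C7 acetyl group, and the C8 ketone from C8–OSiEt3.
2. Feature: ring B (C5, C6, C7, C8, C9, C10) carries C6=C7 and C9=C10 on either side of sp3 C5 and of oxidised C8. This cyclohexa-1,4-diene is cut at C5–C6 and C7–C8 into the diene C5=C10–C9=C8–OSiEt3 (13) and the alkyne C6≡C7 (but-3-yn-2-one 14).
3. Diene 13 ⇒ vinyl iodide 8: C10–C9 bond by Negishi coupling with a Reformatsky reagent, then ester → aldehyde → (E)-silyl dienol ether. 8 ⇒ (S)-3,4-dimethylcyclohex-2-enone 5 by α-iodination, CBS reduction (C1) and silylation.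
4. 5 ⇒ 4-methylcyclohexanone 1 by chiral-amide desymmetrisation (C4), Saegusa oxidation, methyl cuprate addition and a second Saegusa oxidation.
5. Ring order: ring A comes from 1 and is carried through; ring B is closed in the Diels–Alder step.

Key step: step 11

Numbering used in the text (eremophilane): ring A = C1–C2–C3–C4–C5–C10, ring B = C5–C6–C7–C8–C9–C10; methyls on C4 and C5; side chain C11(C13)–C12 on C7.
Assumption: the (R,R)-amide of step 1 is taken to give the (S)-enol silane 2, by analogy with 4-tert-butylcyclohexanone; if the sense is opposite, the (S,S)-amide is used and nothing else changes.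

**Route**

Step 1
Reactants: 1 4-methylcyclohexanone
Product: 2 (S)-trimethyl[(4-methylcyclohex-1-en-1-yl)oxy]silane
Conditions: lithium (R,R)-bis(1-phenylethyl)amide (from the amine and n-BuLi), TMSCl (in situ quench), THF, −100 °C
Reagents that add atoms: chlorotrimethylsilane, C[Si](C)(C)Cl
Why: Enantiotopic-proton-selective kinetic deprotonation of the Cs-symmetric ketone by the C2-symmetric chiral lithium amide with in situ silyl trapping (desymmetrising enolisation) should fix the C4 methyl centre as (S) relative to the new enol double bond.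

Step 2
Reactants: 2 (S)-trimethyl[(4-methylcyclohex-1-en-1-yl)oxy]silane
Product: 3 (S)-4-methylcyclohex-2-en-1-one
Conditions: Pd(OAc)2 (1.05 equiv), MeCN, rt
Reagents that add atoms: none
Why: Saegusa oxidation, in which the palladium enolate formed from the enol silane undergoes β-hydride elimination towards C3 only, should give the enone without touching the γ stereocentre.

Step 3
Reactants: 3 (S)-4-methylcyclohex-2-en-1-one
Product: 4 trimethyl{[(3R,4S)-3,4-dimethylcyclohex-1-en-1-yl]oxy}silane (trans-dimethyl)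
Conditions: Me2CuLi (from MeLi and CuI), TMSCl, THF/Et2O, −78 °C
Reagents that add atoms: lithium dimethylcuprate, [Li+].C[Cu-]C; chlorotrimethylsilane, C[Si](C)(C)Cl
Why: Conjugate addition of the Gilman cuprate anti to the C4 methyl, with TMSCl trapping the enolate regiospecifically as the C1–C2 enol silane; the transient C3 centre is erased in step 4.

Step 4
Reactants: 4 trimethyl{[(3R,4S)-3,4-dimethylcyclohex-1-en-1-yl]oxy}silane
Product: 5 (S)-3,4-dimethylcyclohex-2-en-1-one
Conditions: Pd(OAc)2 (1.05 equiv), MeCN, rt to 40 °C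
Reagents that add atoms: none
Why: A second Saegusa oxidation reintroduces the C2=C3 alkene regiospecifically from the trapped enol silane, so steps 3 and 4 together amount to β-methylation of the enone with the C4 centre intact.

Step 5
Reactants: 5 (S)-3,4-dimethylcyclohex-2-en-1-one
Product: 6 (S)-2-iodo-3,4-dimethylcyclohex-2-en-1-one
Conditions: I2, pyridine/CH2Cl2 (1:1), DMAP (cat.), 0 °C to rt
Reagents that add atoms: iodine, II
Why: α-Iodination of the enone by amine conjugate addition, iodination of the enolate and elimination (Baylis–Hillman-type pathway), known for 3-methylcyclohex-2-enones, gives the vinyl iodide needed for cross-coupling.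

Step 6
Reactants: 6 (S)-2-iodo-3,4-dimethylcyclohex-2-en-1-one
Product: 7 (1R,4S)-2-iodo-3,4-dimethylcyclohex-2-en-1-ol (OH cis to the C4 methyl)
Conditions: (S)-2-methyl-CBS-oxazaborolidine (15 mol %), BH3·SMe2, THF, −20 °C; MeOH quench
Reagents that add atoms: none
Why: CBS reduction with the iodoalkene carbon as the large group should deliver hydride under catalyst control to give the (1R)-carbinol; material of the minor enantiomeric series from step 1 becomes the trans diastereomer and is removed by chromatography.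

Step 7
Reactants: 7 (1R,4S)-2-iodo-3,4-dimethylcyclohex-2-en-1-ol
Product: 8 tert-butyl{[(1R,4S)-2-iodo-3,4-dimethylcyclohex-2-en-1-yl]oxy}dimethylsilane
Conditions: TBSCl, imidazole, DMF, rt
Reagents that add atoms: tert-butyldimethylsilyl chloride, CC(C)(C)[Si](C)(C)Cl
Why: Standard silylation of a secondary allylic alcohol; the bulky silyl ether later shields one face of ring A and survives until step 18.

Step 8
Reactants: 8 tert-butyl{[(1R,4S)-2-iodo-3,4-dimethylcyclohex-2-en-1-yl]oxy}dimethylsilane; 9 ethyl bromoacetate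
Product: 11 ethyl 2-[(3S,6R)-6-(tert-butyldimethylsilyloxy)-2,3-dimethylcyclohex-1-en-1-yl]acetate, via Reformatsky reagent 10 (not isolated)
Conditions: Zn dust (TMSCl-activated), 9, THF, rt; then 8, Pd2(dba)3 (2.5 mol %), XPhos (2-dicyclohexylphosphino-2',4',6'-triisopropylbiphenyl), THF, 60 °C
Reagents that add atoms: none
Why: Negishi-type coupling of a Reformatsky reagent with an alkenyl iodide installs the C9–C8 unit on C10 without any acid hydrolysis of a dienyl ether, which would protonate at C5 and move the C5=C10 alkene into conjugation.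

Step 9
Reactants: 11 ethyl 2-[(3S,6R)-6-(tert-butyldimethylsilyloxy)-2,3-dimethylcyclohex-1-en-1-yl]acetate
Product: 12 2-[(3S,6R)-6-(tert-butyldimethylsilyloxy)-2,3-dimethylcyclohex-1-en-1-yl]acetaldehyde
Conditions: i-Bu2AlH (1.1 equiv), CH2Cl2, −78 °C; aq. potassium sodium tartrate work-up; used crude
Reagents that add atoms: none
Why: Partial ester reduction at −78 °C stops at the tetrahedral aluminium hemiacetal, which releases the β,γ-unsaturated aldehyde only on neutral work-up, so the tetrasubstituted alkene should not migrate.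

Step 10
Reactants: 12 2-[(3S,6R)-6-(tert-butyldimethylsilyloxy)-2,3-dimethylcyclohex-1-en-1-yl]acetaldehyde
Product: 13 tert-butyl{[(1R,4S)-3,4-dimethyl-2-[(E)-2-(triethylsilyloxy)ethenyl]cyclohex-2-en-1-yl]oxy}dimethylsilane (ring A diene)
Conditions: TESOTf, Et3N, CH2Cl2, −78 °C to rt (held at rt to equilibrate)
Reagents that add atoms: triethylsilyl trifluoromethanesulfonate, CC[Si](CC)(CC)OS(=O)(=O)C(F)(F)F
Why: Soft enolisation (silyl triflate/amine) can only remove a C9 proton and so gives the 1-silyloxydiene; under equilibrating conditions the (E)-isomer should dominate because a (Z)-silyloxy group would clash with the C1/C5-substituted ring.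

Step 11
Reactants: 13 ring A diene; 14 but-3-yn-2-one
Product: 15 1-[(2S,4aS,5S,8R)-8-(tert-butyldimethylsilyloxy)-4a,5-dimethyl-2-(triethylsilyloxy)-2,4a,5,6,7,8-hexahydronaphthalen-3-yl]ethan-1-one (ring B 1,4-diene with C7 acetyl and C8 OSiEt3)
Conditions: 14 (4 equiv), toluene, BHT (trace), 90 °C, sealed tube
Reagents that add atoms: none
Why: A concerted but asynchronous, suprafacial normal-demand [4+2] cycloaddition in which the nucleophilic diene terminus C5 (remote from the silyloxy donor on C8) bonds to the unsubstituted β-carbon C6 of the ynone while C8 bonds to C7; the closest known reaction type is the Diels–Alder addition of 1-silyloxy-1,3-dienes and of 2-methyl-1-vinylcyclohexenes to ynones and acetylenic esters. Ring B is closed by this intermolecular [4+2] annulation onto ring A, the alkyne supplying C6=C7 and the diene leaving C9=C10, so the skipped diene with C8 at the alcohol level results. The quaternary C5 centre is controlled by ring A: the C4 methyl and the C1 silyloxy group lie on the same face, so the dienophile should add to the opposite face and the C5 methyl ends cis to both (5S). C8 follows from suprafacial addition to the (E)-enol ether (OSiEt3 trans to the C5 methyl, 8S) and is erased in step 14. The step needs ortho regioselectivity, secured by the silyloxy donor and by the hindered C5 meeting the unsubstituted alkyne carbon, and enough reactivity to override the inside methyl on C5, for which the linear ynone and the electron-rich diene are chosen.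

Step 12
Reactants: 15 cycloadduct methyl ketone
Product: 16 1-[(2S,4aS,5S,8R)-8-(tert-butyldimethylsilyloxy)-4a,5-dimethyl-2-(triethylsilyloxy)-2,4a,5,6,7,8-hexahydronaphthalen-3-yl]ethenyl trifluoromethanesulfonate
Conditions: KN(SiMe3)2, THF, −78 °C; then PhNTf2, −78 to 0 °C
Reagents that add atoms: N-phenylbis(trifluoromethanesulfonimide), O=S(=O)(N(c1ccccc1)S(=O)(=O)C(F)(F)F)C(F)(F)F
Why: Kinetic deprotonation of the only enolisable position (the acetyl methyl) and O-triflation gives the 2-triflyloxy-1,3-diene; C8–H is not α to the carbonyl and should stay untouched.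

Step 13
Reactants: 16 dienyl triflate with C8 OSiEt3
Product: 17 1-[(2S,4aS,5S,8R)-8-(tert-butyldimethylsilyloxy)-2-hydroxy-4a,5-dimethyl-2,4a,5,6,7,8-hexahydronaphthalen-3-yl]ethenyl trifluoromethanesulfonate
Conditions: HF·pyridine, pyridine, THF, 0 °C; used directly
Reagents that add atoms: none
Why: Buffered fluoride cleaves the triethylsilyl ether selectively in the presence of the tert-butyldimethylsilyl ether, and the non-acidic medium avoids ionisation of the bis-allylic alcohol.

Step 14
Reactants: 17 C8 alcohol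
Product: 18 1-[(4aS,5S,8R)-8-(tert-butyldimethylsilyloxy)-4a,5-dimethyl-2-oxo-2,4a,5,6,7,8-hexahydronaphthalen-3-yl]ethenyl trifluoromethanesulfonate
Conditions: Dess–Martin periodinane, NaHCO3, CH2Cl2, 0 °C to rt
Reagents that add atoms: none
Why: Buffered Dess–Martin oxidation of the bis-allylic alcohol gives the cross-conjugated dienone; C5 is quaternary, so aromatisation is not possible, and no carboxyl group is yet present to lactonise onto C8.

Step 15
Reactants: 18 dienone enol triflate
Product: 19 2-[(4aS,5S,8R)-8-(tert-butyldimethylsilyloxy)-4a,5-dimethyl-2-oxo-2,4a,5,6,7,8-hexahydronaphthalen-3-yl]prop-2-enoic acid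
Conditions: Pd(OAc)2 (5 mol %), dppf (1,1'-bis(diphenylphosphino)ferrocene), KOAc, CO (1 atm), DMF/H2O, 60 °C; work-up at pH 4
Reagents that add atoms: carbon monoxide, [C-]#[O+]; water, O
Why: Palladium-catalysed hydroxycarbonylation of the enol triflate (oxidative addition to zerovalent palladium, CO insertion, hydrolysis of the acyl palladium species) adds C12 as the free acid needed to direct the hydrogenation.

Step 16
Reactants: 19 acrylic acid
Product: 20 (2S)-2-[(4aS,5S,8R)-8-(tert-butyldimethylsilyloxy)-4a,5-dimethyl-2-oxo-2,4a,5,6,7,8-hexahydronaphthalen-3-yl]propanoic acid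
Conditions: Ru(OAc)2[(S)-BINAP] (1 mol %), H2 (100 atm), MeOH, 15 °C
Reagents that add atoms: none
Why: Carboxylate-directed asymmetric hydrogenation of a 2-substituted acrylic acid with Ru–BINAP, in the sense known for 2-arylacrylic acids, should reduce only the 1,1-disubstituted C11=C13 alkene and set C11 as (S) under catalyst control, the hindered trisubstituted ring B alkenes being far slower.

Step 17
Reactants: 20 (11S)-propanoic acid
Product: 21 methyl (2S)-2-[(4aS,5S,8R)-8-(tert-butyldimethylsilyloxy)-4a,5-dimethyl-2-oxo-2,4a,5,6,7,8-hexahydronaphthalen-3-yl]propanoate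
Conditions: TMSCHN2, toluene/MeOH (4:1), 0 °C
Reagents that add atoms: trimethylsilyldiazomethane, C[Si](C)(C)C=[N+]=[N-]
Why: O-Methylation of the acid with TMSCHN2 needs no base, so the epimerisable C11 centre should be preserved.

Step 18
Reactants: 21 methyl ester with C1 silyl ether
Product: 22 methyl (2S)-2-[(4aS,5S,8R)-8-hydroxy-4a,5-dimethyl-2-oxo-2,4a,5,6,7,8-hexahydronaphthalen-3-yl]propanoate
Conditions: HF·pyridine (excess), THF, 0 °C to rt
Reagents that add atoms: none
Why: Fluoride cleavage of the remaining silyl ether under mildly acidic conditions frees the C1 alcohol without epimerising C11 or disturbing the dienone.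

Step 19
Reactants: 22 C1 alcohol; 23 angelic acid
Product: 25 methyl (2S)-2-[(4aS,5S,8R)-4a,5-dimethyl-8-{[(2Z)-2-methylbut-2-enoyl]oxy}-2-oxo-2,4a,5,6,7,8-hexahydronaphthalen-3-yl]propanoate (target), via mixed anhydride 24 (not isolated)
Conditions: 23, 2,4,6-trichlorobenzoyl chloride, Et3N, toluene, rt, filter; then 22, toluene, 80 °C
Reagents that add atoms: none
Why: Acylation with the preformed mixed anhydride (Yamaguchi-type, no nucleophilic catalyst) should transfer the angeloyl group to the hindered C1 alcohol with retention at C1 while keeping Z→E isomerisation to the tiglate low.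

**Compound list**
1 | 4-methylcyclohexanone | CC1CCC(=O)CC1 | starting material
2 | (S)-trimethyl[(4-methylcyclohex-1-en-1-yl)oxy]silane | C[Si](C)(C)OC1=CC[C@@H](C)CC1 | intermediate
3 | (S)-4-methylcyclohex-2-en-1-one | O=C1C=C[C@@H](C)CC1 | intermediate
4 | trimethyl{[(3R,4S)-3,4-dimethylcyclohex-1-en-1-yl]oxy}silane | C[Si](C)(C)OC1=C[C@H](C)[C@@H](C)CC1 | intermediate
5 | (S)-3,4-dimethylcyclohex-2-en-1-one | O=C1C=C(C)[C@@H](C)CC1 | intermediate
6 | (S)-2-iodo-3,4-dimethylcyclohex-2-en-1-one | O=C1C(I)=C(C)[C@@H](C)CC1 | intermediate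
7 | (1R,4S)-2-iodo-3,4-dimethylcyclohex-2-en-1-ol | O[C@@H]1CC[C@H](C)C(C)=C1I | intermediate
8 | tert-butyl{[(1R,4S)-2-iodo-3,4-dimethylcyclohex-2-en-1-yl]oxy}dimethylsilane | CC(C)(C)[Si](C)(C)O[C@@H]1CC[C@H](C)C(C)=C1I | intermediate
9 | ethyl bromoacetate | CCOC(=O)CBr | starting material
10 | (2-ethoxy-2-oxoethyl)zinc bromide (Reformatsky reagent) | CCOC(=O)C[Zn]Br | intermediate
11 | ethyl 2-[(3S,6R)-6-(tert-butyldimethylsilyloxy)-2,3-dimethylcyclohex-1-en-1-yl]acetate | CC(C)(C)[Si](C)(C)O[C@@H]1CC[C@H](C)C(C)=C1CC(=O)OCC | intermediate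
12 | 2-[(3S,6R)-6-(tert-butyldimethylsilyloxy)-2,3-dimethylcyclohex-1-en-1-yl]acetaldehyde | CC(C)(C)[Si](C)(C)O[C@@H]1CC[C@H](C)C(C)=C1CC=O | intermediate
13 | tert-butyl{[(1R,4S)-3,4-dimethyl-2-[(E)-2-(triethylsilyloxy)ethenyl]cyclohex-2-en-1-yl]oxy}dimethylsilane (ring A diene) | CC(C)(C)[Si](C)(C)O[C@@H]1CC[C@H](C)C(C)=C1/C=C/O[Si](CC)(CC)CC | intermediate
14 | but-3-yn-2-one | CC(=O)C#C | starting material
15 | 1-[(2S,4aS,5S,8R)-8-(tert-butyldimethylsilyloxy)-4a,5-dimethyl-2-(triethylsilyloxy)-2,4a,5,6,7,8-hexahydronaphthalen-3-yl]ethan-1-one | CC(C)(C)[Si](C)(C)O[C@@H]1CC[C@H](C)[C@@]2(C)C=C(C(C)=O)[C@@H](O[Si](CC)(CC)CC)C=C12 | intermediate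
16 | 1-[(2S,4aS,5S,8R)-8-(tert-butyldimethylsilyloxy)-4a,5-dimethyl-2-(triethylsilyloxy)-2,4a,5,6,7,8-hexahydronaphthalen-3-yl]ethenyl trifluoromethanesulfonate | CC(C)(C)[Si](C)(C)O[C@@H]1CC[C@H](C)[C@@]2(C)C=C(C(=C)OS(=O)(=O)C(F)(F)F)[C@@H](O[Si](CC)(CC)CC)C=C12 | intermediate
17 | 1-[(2S,4aS,5S,8R)-8-(tert-butyldimethylsilyloxy)-2-hydroxy-4a,5-dimethyl-2,4a,5,6,7,8-hexahydronaphthalen-3-yl]ethenyl trifluoromethanesulfonate | CC(C)(C)[Si](C)(C)O[C@@H]1CC[C@H](C)[C@@]2(C)C=C(C(=C)OS(=O)(=O)C(F)(F)F)[C@@H](O)C=C12 | intermediate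
18 | 1-[(4aS,5S,8R)-8-(tert-butyldimethylsilyloxy)-4a,5-dimethyl-2-oxo-2,4a,5,6,7,8-hexahydronaphthalen-3-yl]ethenyl trifluoromethanesulfonate | CC(C)(C)[Si](C)(C)O[C@@H]1CC[C@H](C)[C@@]2(C)C=C(C(=C)OS(=O)(=O)C(F)(F)F)C(=O)C=C12 | intermediate
19 | 2-[(4aS,5S,8R)-8-(tert-butyldimethylsilyloxy)-4a,5-dimethyl-2-oxo-2,4a,5,6,7,8-hexahydronaphthalen-3-yl]prop-2-enoic acid | CC(C)(C)[Si](C)(C)O[C@@H]1CC[C@H](C)[C@@]2(C)C=C(C(=C)C(=O)O)C(=O)C=C12 | intermediate
20 | (2S)-2-[(4aS,5S,8R)-8-(tert-butyldimethylsilyloxy)-4a,5-dimethyl-2-oxo-2,4a,5,6,7,8-hexahydronaphthalen-3-yl]propanoic acid | CC(C)(C)[Si](C)(C)O[C@@H]1CC[C@H](C)[C@@]2(C)C=C([C@H](C)C(=O)O)C(=O)C=C12 | intermediate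
21 | methyl (2S)-2-[(4aS,5S,8R)-8-(tert-butyldimethylsilyloxy)-4a,5-dimethyl-2-oxo-2,4a,5,6,7,8-hexahydronaphthalen-3-yl]propanoate | CC(C)(C)[Si](C)(C)O[C@@H]1CC[C@H](C)[C@@]2(C)C=C([C@H](C)C(=O)OC)C(=O)C=C12 | intermediate
22 | methyl (2S)-2-[(4aS,5S,8R)-8-hydroxy-4a,5-dimethyl-2-oxo-2,4a,5,6,7,8-hexahydronaphthalen-3-yl]propanoate | O[C@@H]1CC[C@H](C)[C@@]2(C)C=C([C@H](C)C(=O)OC)C(=O)C=C12 | intermediate
23 | angelic acid, (Z)-2-methylbut-2-enoic acid | C/C=C(/C)C(=O)O | starting material
24 | (Z)-2-methylbut-2-enoic 2,4,6-trichlorobenzoic anhydride | C/C=C(/C)C(=O)OC(=O)c1c(Cl)cc(Cl)cc1Cl | intermediate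
25 | methyl (2S)-2-[(4aS,5S,8R)-4a,5-dimethyl-8-{[(2Z)-2-methylbut-2-enoyl]oxy}-2-oxo-2,4a,5,6,7,8-hexahydronaphthalen-3-yl]propanoate | C/C=C(/C)C(=O)O[C@@H]1CC[C@H](C)[C@@]2(C)C=C([C@H](C)C(=O)OC)C(=O)C=C12 | target

**Step count**
Total: 19 steps. Longest linear sequence: 19 steps (1 → 25).

**Steps most likely to fail**

Step 11 (Diels–Alder). Bond formation at the fully substituted C5 terminus may be slow, so that polymerisation of the ynone and thermal or protic loss of the silyl dienol ether outrun ring closure; facial selectivity may also be incomplete. The fallback sets out from 13 and returns at 15. Diene 13 is combined with the more electrophilic propynal (toluene, 0 to 40 °C), which should form the same C5–C6 and C7–C8 bonds and give the C7-formyl cycloadduct F1. Addition of MeMgBr (THF, −78 °C) to the aldehyde gives the secondary allylic alcohol F2 as a mixture of carbinol epimers. Dess–Martin oxidation then returns methyl ketone 15.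

Step 10 (silyl dienol ether). The enolisation may give the (Z)-enol ether, which cannot reach the s-cis geometry, alongside or in place of the (E)-isomer, leaving little reactive diene. The fallback sets out from 8 and returns at 18. Suzuki–Miyaura coupling of 8 with 2-[(E)-2-ethoxyethenyl]-4,4,5,5-tetramethyl-1,3,2-dioxaborolane (Pd(PPh3)4, K3PO4, dioxane/H2O, 80 °C) fixes the geometry and gives the (E)-ethoxydiene F3. Cycloaddition with 14 as in step 11 gives the 8-ethoxy adduct F4, and triflation as in step 12 gives the 8-ethoxy dienyl triflate F5. DDQ in CH2Cl2/pH 7 buffer then oxidises the bis-allylic ether C–H (hydride abstraction, hydrolysis of the oxocarbenium ion) to give dienone triflate 18.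

Step 16 (asymmetric hydrogenation). Hydrogen may also add to the ring B enone alkenes, or facial discrimination at C11 may be incomplete. The fallback sets out from 19 and returns at 21. Esterification of 19 with TMSCHN2 gives the methyl acrylate F6. Hydrogenation with RhCl(PPh3)3 (H2 1 atm, benzene/EtOH), which distinguishes the 1,1-disubstituted alkene from trisubstituted ones, gives 21 together with its C11 epimer F7. The two diastereomers are separated by chromatography, and F7 is re-equilibrated at C11 with DBU in toluene and recycled.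

**Further compounds**
F1 | step 11 | (2S,4aS,5S,8R)-8-(tert-butyldimethylsilyloxy)-4a,5-dimethyl-2-(triethylsilyloxy)-2,4a,5,6,7,8-hexahydronaphthalene-3-carbaldehyde | CC(C)(C)[Si](C)(C)O[C@@H]1CC[C@H](C)[C@@]2(C)C=C(C=O)[C@@H](O[Si](CC)(CC)CC)C=C12
F2 | step 11 | 1-[(2S,4aS,5S,8R)-8-(tert-butyldimethylsilyloxy)-4a,5-dimethyl-2-(triethylsilyloxy)-2,4a,5,6,7,8-hexahydronaphthalen-3-yl]ethan-1-ol (carbinol epimers) | CC(C)(C)[Si](C)(C)O[C@@H]1CC[C@H](C)[C@@]2(C)C=C(C(C)O)[C@@H](O[Si](CC)(CC)CC)C=C12
F3 | step 10 | tert-butyl{[(1R,4S)-2-[(E)-2-ethoxyethenyl]-3,4-dimethylcyclohex-2-en-1-yl]oxy}dimethylsilane | CC(C)(C)[Si](C)(C)O[C@@H]1CC[C@H](C)C(C)=C1/C=C/OCC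
F4 | step 10 | 1-[(2S,4aS,5S,8R)-8-(tert-butyldimethylsilyloxy)-2-ethoxy-4a,5-dimethyl-2,4a,5,6,7,8-hexahydronaphthalen-3-yl]ethan-1-one | CC(C)(C)[Si](C)(C)O[C@@H]1CC[C@H](C)[C@@]2(C)C=C(C(C)=O)[C@@H](OCC)C=C12
F5 | step 10 | 1-[(2S,4aS,5S,8R)-8-(tert-butyldimethylsilyloxy)-2-ethoxy-4a,5-dimethyl-2,4a,5,6,7,8-hexahydronaphthalen-3-yl]ethenyl trifluoromethanesulfonate | CC(C)(C)[Si](C)(C)O[C@@H]1CC[C@H](C)[C@@]2(C)C=C(C(=C)OS(=O)(=O)C(F)(F)F)[C@@H](OCC)C=C12
F6 | step 16 | methyl 2-[(4aS,5S,8R)-8-(tert-butyldimethylsilyloxy)-4a,5-dimethyl-2-oxo-2,4a,5,6,7,8-hexahydronaphthalen-3-yl]prop-2-enoate | CC(C)(C)[Si](C)(C)O[C@@H]1CC[C@H](C)[C@@]2(C)C=C(C(=C)C(=O)OC)C(=O)C=C12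
F7 | step 16 | methyl (2R)-2-[(4aS,5S,8R)-8-(tert-butyldimethylsilyloxy)-4a,5-dimethyl-2-oxo-2,4a,5,6,7,8-hexahydronaphthalen-3-yl]propanoate (C11 epimer of 21) | CC(C)(C)[Si](C)(C)O[C@@H]1CC[C@H](C)[C@@]2(C)C=C([C@@H](C)C(=O)OC)C(=O)C=C12
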